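**Retrosynthetic overview**
1. Target 16 comes from dimethyl ether 15 by chelation-controlled cleavage of the 8-OMe group; 15 comes from 3-allyl lactone 12 and dec-9-en-1-ol 13 by cross-metathesis, then hydrogenation.
2. The lactone ring is the only ring made (the benzene ring is bought); it is closed from bromo homoallylic alcohol 9 by Br–Li exchange, CO2 capture and lactonization.
3. The key C–C bond (C3 to the first side-chain carbon) and the only stereocentre come from aldehyde 4 and an allyl fragment by asymmetric carbonyl allylation with (+)-Ipc2B(allyl).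
4. Aldehyde 4 comes from 3,5-dimethoxyphenylacetic acid 1 by ring bromination, reduction and oxidation.

Assumption: the stereocentre (C3 of the isochromanone) is R, as read from the SMILES; reagents carry a number only when they supply skeleton carbons or lead to such a fragment in the flask.

**Route**

Step 1
Reactants: 1 3,5-dimethoxyphenylacetic acid
Product: 2 2-(2-bromo-3,5-dimethoxyphenyl)acetic acid
Conditions: NBS (1.05 equiv), MeCN, 0 °C to rt
Reagents that add atoms: N-bromosuccinimide, O=C1CCC(=O)N1Br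
Why: Electrophilic aromatic bromination goes to C2 (equivalent to C6), para to one OMe and ortho to the other, because the position between the two OMe groups is more hindered.

Step 2
Reactants: 2 2-(2-bromo-3,5-dimethoxyphenyl)acetic acid
Product: 3 2-(2-bromo-3,5-dimethoxyphenyl)ethan-1-ol
Conditions: BH3·THF (1.5 equiv), THF, 0 °C to rt; then H2O
Reagents that add atoms: none
Why: Borane reduction of a carboxylic acid (via the acyloxyborane) is chemoselective and leaves the aryl bromide and the methyl ethers untouched.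

Step 3
Reactants: 3 2-(2-bromo-3,5-dimethoxyphenyl)ethan-1-ol
Product: 4 2-(2-bromo-3,5-dimethoxyphenyl)acetaldehyde
Conditions: Dess–Martin periodinane (1.2 equiv), CH2Cl2, 0 °C to rt, 1 h; used crude at once
Reagents that add atoms: none
Why: Dess–Martin oxidation stops at the aldehyde under near-neutral conditions, which limits enolization and self-condensation of the arylacetaldehyde.

Step 4
Reactants: 4 2-(2-bromo-3,5-dimethoxyphenyl)acetaldehyde; 5 (+)-B-methoxydiisopinocampheylborane [(+)-Ipc2BOMe, the enantiomer made from (−)-α-pinene]; 6 allylmagnesium bromide CH2=CHCH2MgBr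
Product: 9 (R)-1-(2-bromo-3,5-dimethoxyphenyl)pent-4-en-2-ol, via allylborane (+)-Ipc2B(allyl) 7 (not isolated), via diisopinocampheylborinate ester 8 (not isolated)
Conditions: 5 (1.5 equiv), 6 (1.4 equiv), Et2O, 0 °C to rt, 1 h; then 4, −78 °C, 3 h; then 3 M NaOH, 30% H2O2, 0 °C to rt
Reagents that add atoms: none
Why: Brown asymmetric allylboration through a chair-like six-membered transition state, in which the isopinocampheyl groups from (−)-α-pinene direct the allyl group to the Re face of the aldehyde and so set the (R)-carbinol centre, and which is fast enough at −78 °C to outrun aldehyde self-condensation.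

Step 5
Reactants: 9 (R)-1-(2-bromo-3,5-dimethoxyphenyl)pent-4-en-2-ol
Product: 12 (3R)-6,8-dimethoxy-3-(prop-2-en-1-yl)-3,4-dihydro-1H-isochromen-1-one, via dilithio alkoxide aryllithium 10 (not isolated), via hydroxy acid 11 (not isolated)
Conditions: n-BuLi (2.2 equiv), THF, −78 °C, 30 min; CO2 (g), −78 °C to rt; 2 M HCl; then TsOH·H2O (cat.), PhMe, 60 °C
Reagents that add atoms: carbon dioxide, O=C=O
Why: Deprotonation of the alcohol and bromine–lithium exchange give a dianion whose aryllithium is carboxylated by CO2, and the resulting hydroxy acid closes to the six-membered lactone under acid catalysis without touching the C–O bond of the stereocentre.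

Step 6
Reactants: 12 (3R)-6,8-dimethoxy-3-(prop-2-en-1-yl)-3,4-dihydro-1H-isochromen-1-one; 13 dec-9-en-1-ol
Product: 14 (3R)-3-[(2E)-11-hydroxyundec-2-en-1-yl]-6,8-dimethoxy-3,4-dihydro-1H-isochromen-1-one (E major, some Z)
Conditions: 13 (3 equiv), second-generation Grubbs catalyst RuCl2(=CHPh)(PCy3)(H2IMes) (5 mol%), CH2Cl2, 40 °C
Reagents that add atoms: none
Why: Olefin cross-metathesis of two unhindered terminal alkenes is driven by loss of ethene and by the excess of cheap 13, and the E/Z ratio does not matter because the double bond is hydrogenated next.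

Step 7
Reactants: 14 (3R)-3-[(2E)-11-hydroxyundec-2-en-1-yl]-6,8-dimethoxy-3,4-dihydro-1H-isochromen-1-one
Product: 15 (3R)-3-(11-hydroxyundecyl)-6,8-dimethoxy-3,4-dihydro-1H-isochromen-1-one
Conditions: H2 (1 atm), 10% Pd/C, EtOAc, rt
Reagents that add atoms: none
Why: Heterogeneous catalytic hydrogenation saturates the disubstituted alkene, while the lactone, the aryl ethers and the non-benzylic C3–O bond are inert.

Step 8
Reactants: 15 (3R)-3-(11-hydroxyundecyl)-6,8-dimethoxy-3,4-dihydro-1H-isochromen-1-one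
Product: 16 (3R)-8-hydroxy-3-(11-hydroxyundecyl)-6-methoxy-3,4-dihydro-1H-isochromen-1-one
Conditions: BCl3 (1 M in CH2Cl2, 3.5 equiv), CH2Cl2, −78 to 0 °C; then H2O, 0 °C
Reagents that add atoms: none
Why: Chelation-controlled Lewis-acid ether cleavage, in which BCl3 bridges the lactone carbonyl and the peri 8-OMe and removes only that methyl group, while the 6-OMe stays, the primary alcohol is only borylated until work-up and the stereocentre is not involved.

**Compound list**
1 | 3,5-dimethoxyphenylacetic acid | COc1cc(CC(=O)O)cc(OC)c1 | starting material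
2 | 2-(2-bromo-3,5-dimethoxyphenyl)acetic acid | COc1cc(OC)c(Br)c(CC(=O)O)c1 | intermediate
3 | 2-(2-bromo-3,5-dimethoxyphenyl)ethan-1-ol | COc1cc(OC)c(Br)c(CCO)c1 | intermediate
4 | 2-(2-bromo-3,5-dimethoxyphenyl)acetaldehyde | COc1cc(OC)c(Br)c(CC=O)c1 | intermediate
5 | (+)-B-methoxydiisopinocampheylborane, (+)-Ipc2BOMe, from (−)-α-pinene | COB([C@H]1C[C@H]2C[C@@H]([C@@H]1C)C2(C)C)[C@H]1C[C@H]2C[C@@H]([C@@H]1C)C2(C)C | starting material
6 | allylmagnesium bromide | C=CC[Mg]Br | starting material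
7 | (+)-B-allyldiisopinocampheylborane, (+)-Ipc2B(allyl) | C=CCB([C@H]1C[C@H]2C[C@@H]([C@@H]1C)C2(C)C)[C@H]1C[C@H]2C[C@@H]([C@@H]1C)C2(C)C | intermediate
8 | (R)-1-(2-bromo-3,5-dimethoxyphenyl)pent-4-en-2-yl diisopinocampheylborinate | COc1cc(OC)c(Br)c(C[C@@H](CC=C)OB([C@H]2C[C@H]3C[C@@H]([C@@H]2C)C3(C)C)[C@H]2C[C@H]3C[C@@H]([C@@H]2C)C3(C)C)c1 | intermediate
9 | (R)-1-(2-bromo-3,5-dimethoxyphenyl)pent-4-en-2-ol | COc1cc(OC)c(Br)c(C[C@@H](CC=C)O)c1 | intermediate
10 | lithium (R)-1-(2-lithio-3,5-dimethoxyphenyl)pent-4-en-2-olate | COc1cc(OC)c([Li])c(C[C@@H](CC=C)O[Li])c1 | intermediate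
11 | (R)-2-(2-hydroxypent-4-en-1-yl)-4,6-dimethoxybenzoic acid | COc1cc(OC)c(C(=O)O)c(C[C@@H](CC=C)O)c1 | intermediate
12 | (3R)-6,8-dimethoxy-3-(prop-2-en-1-yl)-3,4-dihydro-1H-isochromen-1-one | COc1cc(OC)c2c(c1)C[C@@H](CC=C)OC2=O | intermediate
13 | dec-9-en-1-ol | C=CCCCCCCCCO | starting material
14 | (3R)-3-[(2E)-11-hydroxyundec-2-en-1-yl]-6,8-dimethoxy-3,4-dihydro-1H-isochromen-1-one | COc1cc(OC)c2c(c1)C[C@@H](C/C=C/CCCCCCCCO)OC2=O | intermediate
15 | (3R)-3-(11-hydroxyundecyl)-6,8-dimethoxy-3,4-dihydro-1H-isochromen-1-one | COc1cc(OC)c2c(c1)C[C@@H](CCCCCCCCCCCO)OC2=O | intermediate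
16 | (3R)-8-hydroxy-3-(11-hydroxyundecyl)-6-methoxy-3,4-dihydro-1H-isochromen-1-one (CNP0140068.1) | COc1cc(O)c2c(c1)C[C@@H](CCCCCCCCCCCO)OC2=O | target

**Step count and risks**
Total steps: 8. Longest linear sequence: 8 steps (1 to 16); 5, 6 and 13 are bought.

Most likely to fail:

Step 4. The arylacetaldehyde 4 can self-condense, and the ee (usually 90–95% for this reagent class) depends on reagent quality; a shortfall in ee can be corrected by recrystallizing lactone 12 or 15. Fallback, setting out from acid 2 and coming back to the route at 9 (steps 2 and 3 are then not used): the stereocentre is set by hydrogenation of a β-keto ester instead. Acid 2 is activated with CDI in THF to 2-(2-bromo-3,5-dimethoxyphenyl)-1-(imidazol-1-yl)ethan-1-one F1, which is condensed in the same flask with KO2CCH2CO2Me, MgCl2 and Et3N (decarboxylative Claisen condensation) to methyl 4-(2-bromo-3,5-dimethoxyphenyl)-3-oxobutanoate F2. Noyori hydrogenation with RuCl2[(S)-BINAP] (H2 50 bar, MeOH, 50 °C) gives methyl (S)-4-(2-bromo-3,5-dimethoxyphenyl)-3-hydroxybutanoate F3, which has the same spatial arrangement as 9 (the descriptor is S only because CH2CO2Me outranks CH2Ar). TBSCl and imidazole in DMF give methyl (S)-4-(2-bromo-3,5-dimethoxyphenyl)-3-[(tert-butyldimethylsilyl)oxy]butanoate F4, and i-Bu2AlH in CH2Cl2 at −78 °C gives (S)-4-(2-bromo-3,5-dimethoxyphenyl)-3-[(tert-butyldimethylsilyl)oxy]butanal F5. Methylenetriphenylphosphorane F6, made in THF from Ph3PCH3Br and KOC(CH3)3, converts F5 into tert-butyl{[(R)-1-(2-bromo-3,5-dimethoxyphenyl)pent-4-en-2-yl]oxy}dimethylsilane F7, and Bu4NF in THF gives 9.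

Step 5. The dianion may be quenched or alkylated before CO2 capture, or the hydroxy acid may lactonize poorly. Fallback, setting out from 9 and coming back at 12: the carbonyl carbon is delivered intramolecularly. NaH and Et2NCOCl in THF give (R)-1-(2-bromo-3,5-dimethoxyphenyl)pent-4-en-2-yl diethylcarbamate F8. Treatment with t-BuLi (2.1 equiv, THF, −78 °C) causes bromine–lithium exchange and an immediate 1,5 O-to-C carbamoyl shift to (R)-N,N-diethyl-2-(2-hydroxypent-4-en-1-yl)-4,6-dimethoxybenzamide F9. Heating F9 with TsOH·H2O in toluene closes the lactone 12 with loss of diethylamine.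

Step 6. Homodimerization or double-bond migration may lower the yield of the cross product. Fallback, setting out from 12 and coming back at 15: the chain is joined by a Wittig reaction instead. 9-BBN in THF adds to the allyl group to give (3R)-3-[3-(9-borabicyclo[3.3.1]nonan-9-yl)propyl]-6,8-dimethoxy-3,4-dihydro-1H-isochromen-1-one F10, which NaBO3·4H2O oxidizes to (3R)-3-(3-hydroxypropyl)-6,8-dimethoxy-3,4-dihydro-1H-isochromen-1-one F11. Dess–Martin oxidation gives 3-[(3R)-6,8-dimethoxy-1-oxo-3,4-dihydro-1H-isochromen-3-yl]propanal F12. Separately, 8-bromooctan-1-ol and PPh3 in refluxing MeCN give (8-hydroxyoctyl)triphenylphosphonium bromide F13, which NaN(SiMe3)2 (2 equiv, THF, −78 °C) converts into sodium 8-(triphenylphosphoranylidene)octan-1-olate F14. F14 and F12 give (3R)-3-[(3Z)-11-hydroxyundec-3-en-1-yl]-6,8-dimethoxy-3,4-dihydro-1H-isochromen-1-one F15, and H2 over 10% Pd/C in EtOAc gives 15.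

**Further compounds**
F1 | step 4 | 2-(2-bromo-3,5-dimethoxyphenyl)-1-(imidazol-1-yl)ethan-1-one | COc1cc(OC)c(Br)c(CC(=O)n2ccnc2)c1
F2 | step 4 | methyl 4-(2-bromo-3,5-dimethoxyphenyl)-3-oxobutanoate | COc1cc(OC)c(Br)c(CC(=O)CC(=O)OC)c1
F3 | step 4 | methyl (S)-4-(2-bromo-3,5-dimethoxyphenyl)-3-hydroxybutanoate | COc1cc(OC)c(Br)c(C[C@@H](CC(=O)OC)O)c1
F4 | step 4 | methyl (S)-4-(2-bromo-3,5-dimethoxyphenyl)-3-[(tert-butyldimethylsilyl)oxy]butanoate | COc1cc(OC)c(Br)c(C[C@@H](CC(=O)OC)O[Si](C)(C)C(C)(C)C)c1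
F5 | step 4 | (S)-4-(2-bromo-3,5-dimethoxyphenyl)-3-[(tert-butyldimethylsilyl)oxy]butanal | COc1cc(OC)c(Br)c(C[C@@H](CC=O)O[Si](C)(C)C(C)(C)C)c1
F6 | step 4 | methylenetriphenylphosphorane | C=P(c1ccccc1)(c1ccccc1)c1ccccc1
F7 | step 4 | tert-butyl{[(R)-1-(2-bromo-3,5-dimethoxyphenyl)pent-4-en-2-yl]oxy}dimethylsilane | COc1cc(OC)c(Br)c(C[C@@H](CC=C)O[Si](C)(C)C(C)(C)C)c1
F8 | step 5 | (R)-1-(2-bromo-3,5-dimethoxyphenyl)pent-4-en-2-yl diethylcarbamate | COc1cc(OC)c(Br)c(C[C@@H](CC=C)OC(=O)N(CC)CC)c1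
F9 | step 5 | (R)-N,N-diethyl-2-(2-hydroxypent-4-en-1-yl)-4,6-dimethoxybenzamide | CCN(CC)C(=O)c1c(OC)cc(OC)cc1C[C@@H](CC=C)O
F10 | step 6 | (3R)-3-[3-(9-borabicyclo[3.3.1]nonan-9-yl)propyl]-6,8-dimethoxy-3,4-dihydro-1H-isochromen-1-one | COc1cc(OC)c2c(c1)C[C@@H](CCCB1C3CCCC1CCC3)OC2=O
F11 | step 6 | (3R)-3-(3-hydroxypropyl)-6,8-dimethoxy-3,4-dihydro-1H-isochromen-1-one | COc1cc(OC)c2c(c1)C[C@@H](CCCO)OC2=O
F12 | step 6 | 3-[(3R)-6,8-dimethoxy-1-oxo-3,4-dihydro-1H-isochromen-3-yl]propanal | COc1cc(OC)c2c(c1)C[C@@H](CCC=O)OC2=O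
F13 | step 6 | (8-hydroxyoctyl)triphenylphosphonium bromide | OCCCCCCCC[P+](c1ccccc1)(c1ccccc1)c1ccccc1.[Br-]
F14 | step 6 | sodium 8-(triphenylphosphoranylidene)octan-1-olate | [Na+].[O-]CCCCCCCC=P(c1ccccc1)(c1ccccc1)c1ccccc1
F15 | step 6 | (3R)-3-[(3Z)-11-hydroxyundec-3-en-1-yl]-6,8-dimethoxy-3,4-dihydro-1H-isochromen-1-one | COc1cc(OC)c2c(c1)C[C@@H](CC/C=C\CCCCCCCO)OC2=O
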